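**Retrosynthetic overview**

1. Target 21 is the protonated form of dipotassium salt 20, which comes from 7-O/3-O-selective sulfation of tamarixetin 18; 18 comes from hydrogenolysis of tetrabenzyl flavonol 17.
2. The strategy rests on O1 of ring C, which bridges C2 (the carbon bearing ring B) and C8a of ring A. C8a lies ortho to the C4 carbonyl, so a bromide there is activated and the enol oxygen on C2 is placed for a six-membered closure. Disconnecting O1–C8a (copper-catalysed enol O-arylation) leads to bromo diketone 16, which already carries the C3 oxygen as a benzyl ether.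
3. 16 is opened at the C3–C4 bond: aldol addition of the enolate of α-benzyloxy ketone 13 to bromo aldehyde 5, then oxidation.
4. 5 comes from Vilsmeier formylation of dibenzylated 5-bromoresorcinol, ortho to bromine; 13 comes from an aryllithium (benzylated 5-bromo-2-methoxyphenol) and the Weinreb amide of benzyloxyacetic acid.
5. Ring order: rings A and B are bought as arenes; ring C is the only ring made, in step 8.

Key step: step 8

Assumption: the target is taken as the free bis(hydrogen sulfate) as drawn; because such half esters are hydrolytically labile as free acids, the material is purified and stored as its dipotassium salt and protonated only in the last operation.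

**Route**

Step 1
Reactants: 1 5-bromoresorcinol; 2 benzyl bromide
Product: 3 1,3-bis(benzyloxy)-5-bromobenzene
Conditions: BnBr (2.2 equiv), K2CO3, DMF, rt → 60 °C
Reagents that add atoms: benzyl bromide (compound 2), BrCc1ccccc1
Why: Williamson ether synthesis; both phenoxides are O-benzylated under carbonate and the aryl bromide is inert.

Step 2
Reactants: 3 1,3-bis(benzyloxy)-5-bromobenzene
Product: 5 2,4-bis(benzyloxy)-6-bromobenzaldehyde, via aryliminium dichlorophosphate 4 (not isolated)
Conditions: POCl3 (1.5 equiv), DMF, 0 → 75 °C; then aq NaOAc, rt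
Reagents that add atoms: N,N-dimethylformamide, CN(C)C=O; water, O
Why: Vilsmeier–Haack formylation; the chloroiminium ion should attack one of the two symmetry-equivalent positions ortho to bromine (each ortho to one benzyloxy group and para to the other), the regiochemistry known for the corresponding dimethyl ether, and hydrolysis of 4 gives the aldehyde, with any 4-bromo-2,6-isomer removed by crystallisation.

Step 3
Reactants: 6 5-bromo-2-methoxyphenol; 2 benzyl bromide
Product: 7 2-(benzyloxy)-4-bromo-1-methoxybenzene
Conditions: BnBr (1.1 equiv), K2CO3, DMF, rt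
Reagents that add atoms: benzyl bromide (compound 2), BrCc1ccccc1
Why: Williamson ether synthesis on the single phenol.

Step 4
Reactants: 8 2-(benzyloxy)acetyl chloride; 9 N,O-dimethylhydroxylamine hydrochloride
Product: 10 2-(benzyloxy)-N-methoxy-N-methylacetamide
Conditions: Et3N (2.2 equiv), CH2Cl2, 0 °C → rt
Reagents that add atoms: none
Why: N-acylation of the hydroxylamine by the acid chloride (Weinreb amide formation) is fast and clean with an amine base.

Step 5
Reactants: 7 2-(benzyloxy)-4-bromo-1-methoxybenzene; 10 2-(benzyloxy)-N-methoxy-N-methylacetamide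
Product: 13 2-(benzyloxy)-1-[3-(benzyloxy)-4-methoxyphenyl]ethan-1-one, via aryllithium 11 (not isolated), via lithium hemiaminal chelate 12 (not isolated)
Conditions: n-BuLi (1.05 equiv), THF, −78 °C; then 10, −78 → 0 °C; then 1 M HCl
Reagents that add atoms: none
Why: Bromine–lithium exchange followed by Weinreb ketone synthesis; the chelated tetrahedral adduct 12 prevents over-addition and collapses to the ketone only on acidic quench.

Step 6
Reactants: 13 2-(benzyloxy)-1-[3-(benzyloxy)-4-methoxyphenyl]ethan-1-one; 5 2,4-bis(benzyloxy)-6-bromobenzaldehyde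
Product: 15 2-(benzyloxy)-3-[2,4-bis(benzyloxy)-6-bromophenyl]-1-[3-(benzyloxy)-4-methoxyphenyl]-3-hydroxypropan-1-one (racemic syn/anti mixture), via lithium Z-enolate 14 (not isolated)
Conditions: LDA (1.1 equiv), THF, −78 °C; then 5, −78 °C; AcOH/THF quench at −78 °C
Reagents that add atoms: none
Why: Directed aldol addition of a preformed, chelated lithium enolate to a non-enolisable aldehyde; the two new stereocentres form without control, which is acceptable because both are erased in steps 7 and 8.

Step 7
Reactants: 15 aldol adduct
Product: 16 2-(benzyloxy)-1-[2,4-bis(benzyloxy)-6-bromophenyl]-3-[3-(benzyloxy)-4-methoxyphenyl]propane-1,3-dione (racemic, enolisable)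
Conditions: Dess–Martin periodinane (1.2 equiv), CH2Cl2, 0 °C → rt
Reagents that add atoms: none
Why: Dess–Martin oxidation of the secondary benzylic alcohol converges both diastereomers onto one 1,3-diketone under near-neutral conditions that leave the benzyl ethers and the aryl bromide untouched.

Step 8
Reactants: 16 bromo 1,3-diketone
Product: 17 3,5,7-tris(benzyloxy)-2-[3-(benzyloxy)-4-methoxyphenyl]-4H-chromen-4-one (3,5,7,3'-tetra-O-benzyl-4'-O-methylquercetin)
Conditions: CuI (10 mol %), 1,10-phenanthroline (20 mol %), K2CO3 (2 equiv), dry degassed DMF, 95 °C, argon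
Reagents that add atoms: none
Why: K2CO3 removes the acidic central C–H of 16 and the enolate binds monovalent copper through the oxygen of the carbonyl attached to ring B (the future O1); oxidative addition into the C8a–Br bond, which is ortho to the ring A carbonyl and meta to both benzyloxy groups, gives a trivalent copper aryl enolate, and reductive elimination forms O1–C8a. This is an intramolecular Ullmann-type C–O coupling, the known copper-catalysed cyclisation of 1-(2-haloaryl)-1,3-diketones to flavones and chromones. Ring C closes as a six-membered ring (formally a 6-exo-trig attack of oxygen on C8a, the reductive elimination proceeding from a seven-membered copper chelate), and the gain of the aromatic 4-pyranone drives the step. No stereocentre is formed, and the racemic centre of 16 disappears as that carbon becomes sp2 C3. The selectivity needed is O- over C-arylation and the choice between the two enolate oxygens; C-arylation or attack by the ring A carbonyl oxygen would give four-membered rings, so only the distal oxygen can close, and the benzyloxy group on the central carbon is carried through as the C3 oxygen. A dry, degassed and moderately dilute medium is chosen to hold back retro-Claisen cleavage and intermolecular coupling.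

Step 9
Reactants: 17 tetrabenzyl flavonol
Product: 18 tamarixetin (3,5,7-trihydroxy-2-(3-hydroxy-4-methoxyphenyl)-4H-chromen-4-one)
Conditions: H2 (1 atm), 10% Pd/C, THF/MeOH 1:1, rt
Reagents that add atoms: none
Why: Catalytic hydrogenolysis cleaves the three aryl benzyl ethers and the C3 benzyl enol ether, while the aryl methyl ether and the C2=C3 bond of the aromatic pyranone should survive these mild conditions.

Step 10
Reactants: 18 tamarixetin
Product: 20 dipotassium salt of the target, via bis(tetrabutylammonium) disulfate 19 (not isolated)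
Conditions: Bu4N·HSO4 (6 equiv), DCC (12 equiv), pyridine, 4 °C → rt, followed by HPLC; then KOAc, MeOH; Sephadex LH-20 (H2O/MeOH)
Reagents that add atoms: tetrabutylammonium hydrogen sulfate, CCCC[N+](CCCC)(CCCC)CCCC.OS(=O)(=O)[O-]; potassium acetate, CC(=O)[O-].[K+]
Why: Carbodiimide-mediated sulfation; the DCC-activated hydrogen sulfate transfers SO3 first to the most acidic 7-OH and then to the 3-OH, whereas the 5-OH is held in a hydrogen bond to the C4 carbonyl and the 3'-OH (least acidic, ortho to the methoxy group) is expected to be spared, in line with the known behaviour of this reagent pair toward flavonols.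

Step 11
Reactants: 20 dipotassium salt of the target
Product: 21 CNP0574123.0
Conditions: Dowex 50W-X8 (H+ form), H2O, 0–5 °C; immediate lyophilisation
Reagents that add atoms: none
Why: Cation exchange on a sulfonic acid resin replaces potassium by protons without any bond change; cold, brief handling limits acid-catalysed hydrolysis of the sulfate half esters.

**Compound list**

1 | 5-bromoresorcinol (5-bromobenzene-1,3-diol) | Oc1cc(O)cc(Br)c1 | starting material
2 | benzyl bromide | BrCc1ccccc1 | starting material
3 | 1,3-bis(benzyloxy)-5-bromobenzene | Brc1cc(OCc2ccccc2)cc(OCc2ccccc2)c1 | intermediate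
4 | {[2,4-bis(benzyloxy)-6-bromophenyl]methylidene}dimethyliminium dichlorophosphate | C[N+](C)=Cc1c(Br)cc(OCc2ccccc2)cc1OCc1ccccc1.[O-]P(=O)(Cl)Cl | intermediate (not isolated)
5 | 2,4-bis(benzyloxy)-6-bromobenzaldehyde | O=Cc1c(Br)cc(OCc2ccccc2)cc1OCc1ccccc1 | intermediate
6 | 5-bromo-2-methoxyphenol | COc1ccc(Br)cc1O | starting material
7 | 2-(benzyloxy)-4-bromo-1-methoxybenzene | COc1ccc(Br)cc1OCc1ccccc1 | intermediate
8 | 2-(benzyloxy)acetyl chloride | O=C(Cl)COCc1ccccc1 | starting material
9 | N,O-dimethylhydroxylamine hydrochloride | CNOC.Cl | starting material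
10 | 2-(benzyloxy)-N-methoxy-N-methylacetamide | CON(C)C(=O)COCc1ccccc1 | intermediate
11 | [3-(benzyloxy)-4-methoxyphenyl]lithium | [Li]c1ccc(OC)c(OCc2ccccc2)c1 | intermediate (not isolated)
12 | lithium 2-(benzyloxy)-1-[3-(benzyloxy)-4-methoxyphenyl]-1-[methoxy(methyl)amino]ethan-1-olate (racemic chelate) | [Li]OC(COCc1ccccc1)(N(C)OC)c1ccc(OC)c(OCc2ccccc2)c1 | intermediate (not isolated)
13 | 2-(benzyloxy)-1-[3-(benzyloxy)-4-methoxyphenyl]ethan-1-one | COc1ccc(C(=O)COCc2ccccc2)cc1OCc1ccccc1 | intermediate
14 | lithium (Z)-2-(benzyloxy)-1-[3-(benzyloxy)-4-methoxyphenyl]ethen-1-olate | [Li]O/C(=C\OCc1ccccc1)c1ccc(OC)c(OCc2ccccc2)c1 | intermediate (not isolated)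
15 | 2-(benzyloxy)-3-[2,4-bis(benzyloxy)-6-bromophenyl]-1-[3-(benzyloxy)-4-methoxyphenyl]-3-hydroxypropan-1-one (racemic mixture of syn and anti diastereomers) | COc1ccc(C(=O)C(OCc2ccccc2)C(O)c2c(Br)cc(OCc3ccccc3)cc2OCc2ccccc2)cc1OCc1ccccc1 | intermediate
16 | 2-(benzyloxy)-1-[2,4-bis(benzyloxy)-6-bromophenyl]-3-[3-(benzyloxy)-4-methoxyphenyl]propane-1,3-dione (racemic, enolisable) | COc1ccc(C(=O)C(OCc2ccccc2)C(=O)c2c(Br)cc(OCc3ccccc3)cc2OCc2ccccc2)cc1OCc1ccccc1 | intermediate
17 | 3,5,7-tris(benzyloxy)-2-[3-(benzyloxy)-4-methoxyphenyl]-4H-chromen-4-one | COc1ccc(-c2oc3cc(OCc4ccccc4)cc(OCc4ccccc4)c3c(=O)c2OCc2ccccc2)cc1OCc1ccccc1 | intermediate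
18 | tamarixetin (4'-O-methylquercetin) | COc1ccc(-c2oc3cc(O)cc(O)c3c(=O)c2O)cc1O | intermediate
19 | bis(tetrabutylammonium) salt of the target | COc1ccc(-c2oc3cc(OS(=O)(=O)[O-])cc(O)c3c(=O)c2OS(=O)(=O)[O-])cc1O.CCCC[N+](CCCC)(CCCC)CCCC.CCCC[N+](CCCC)(CCCC)CCCC | intermediate (not isolated)
20 | dipotassium salt of the target | COc1ccc(-c2oc3cc(OS(=O)(=O)[O-])cc(O)c3c(=O)c2OS(=O)(=O)[O-])cc1O.[K+].[K+] | intermediate
21 | 5-hydroxy-2-(3-hydroxy-4-methoxyphenyl)-4-oxo-4H-chromene-3,7-diyl bis(hydrogen sulfate) | COc1ccc(-c2oc3cc(OS(=O)(=O)O)cc(O)c3c(=O)c2OS(=O)(=O)O)cc1O | target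

**Step count**

Total steps: 11. Longest linear sequence: 8 steps (steps 1, 2, 6, 7, 8, 9, 10, 11; the branch through steps 3 or 4, then 5, is equally long).

**Steps most likely to fail**

Step 8 (ring C closure). The 2-benzyloxy-1,3-diketone may fragment by retro-Claisen cleavage in hot carbonate, or C–Br activation may stall at the crowded ring A (its aroyl group is twisted by two ortho substituents) and end in protodebromination. The fallback sets out from 16 and comes back at 17. The bromide is exchanged for a hydroxyl group and ring C is closed by dehydration, so that O1–C2 is formed in the closure. Miyaura borylation of 16 (B2pin2, Pd(dppf)Cl2, KOAc, dioxane, 80 °C) should give the aryl pinacol boronate F1. Oxidation with NaBO3·4H2O in THF/H2O at rt should give the 2-hydroxyaryl 1,3-diketone F2. Warming F2 with catalytic TsOH in toluene should dehydrate it to 17.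

Step 10 (sulfation). Regiocontrol may be lost, the reaction stopping at the 7-monosulfate or running on to the 3'-hydroxyl, which would leave ionic mixtures that are hard to separate. The fallback sets out from 18 and comes back at 20. Treatment of 18 with 2,2,2-trichloroethyl chlorosulfate (2.1 equiv), Et3N and DMAP in THF at 0 °C should give the neutral 3,7-bis(2,2,2-trichloroethyl sulfate) diester F3. F3 can be separated from regioisomeric and over-sulfated diesters on silica gel and its substitution pattern checked before unmasking. Zn dust and HCOONH4 in MeOH at rt should then release the diammonium disulfate F4, and KOAc in MeOH should precipitate 20.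

Step 6 (aldol). The addition to the hindered, electron-rich aldehyde may reverse (retro-aldol of the aldolate on warming or quench) or proton transfer may limit conversion. The fallback sets out from 5 and comes back at 16, leaving out step 7. Pinnick oxidation of 5 (NaClO2, NaH2PO4, 2-methyl-2-butene, t-BuOH/H2O) should give 2,4-bis(benzyloxy)-6-bromobenzoic acid F5. (COCl)2 with catalytic DMF in CH2Cl2 should give 2,4-bis(benzyloxy)-6-bromobenzoyl chloride F6. Addition of F6 to two equivalents of lithium enolate 14 in THF at −78 °C (Claisen-type C-acylation, the second equivalent taking up the acidic proton of the product) should give 16 directly.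

**Further compounds**

F1 | step 8 | 2-(benzyloxy)-1-[2,4-bis(benzyloxy)-6-(4,4,5,5-tetramethyl-1,3,2-dioxaborolan-2-yl)phenyl]-3-[3-(benzyloxy)-4-methoxyphenyl]propane-1,3-dione | COc1ccc(C(=O)C(OCc2ccccc2)C(=O)c2c(B3OC(C)(C)C(C)(C)O3)cc(OCc3ccccc3)cc2OCc2ccccc2)cc1OCc1ccccc1
F2 | step 8 | 2-(benzyloxy)-1-[2,4-bis(benzyloxy)-6-hydroxyphenyl]-3-[3-(benzyloxy)-4-methoxyphenyl]propane-1,3-dione | COc1ccc(C(=O)C(OCc2ccccc2)C(=O)c2c(O)cc(OCc3ccccc3)cc2OCc2ccccc2)cc1OCc1ccccc1
F3 | step 10 | 3,7-bis(2,2,2-trichloroethyl) ester of the target | COc1ccc(-c2oc3cc(OS(=O)(=O)OCC(Cl)(Cl)Cl)cc(O)c3c(=O)c2OS(=O)(=O)OCC(Cl)(Cl)Cl)cc1O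
F4 | step 10 | diammonium salt of the target | COc1ccc(-c2oc3cc(OS(=O)(=O)[O-])cc(O)c3c(=O)c2OS(=O)(=O)[O-])cc1O.[NH4+].[NH4+]
F5 | step 6 | 2,4-bis(benzyloxy)-6-bromobenzoic acid | O=C(O)c1c(Br)cc(OCc2ccccc2)cc1OCc1ccccc1
F6 | step 6 | 2,4-bis(benzyloxy)-6-bromobenzoyl chloride | O=C(Cl)c1c(Br)cc(OCc2ccccc2)cc1OCc1ccccc1
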